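## Retrosynthetic overview

1. Target 21 ⇒ bicyclic vinylogous ester 18 + benzaldehyde 19 (C3 lithiation/addition, then alcohol oxidation).
2. 18 ⇒ cis-hydrindane tertiary alcohol 17 by an oxidative 1,2-alkyl shift (semipinacol ring expansion): the five-membered ring grows into the bridged cyclohexanone and C1 becomes quaternary.
3. 17 ⇒ 16 ⇒ 15 ⇒ ketone 12 + diketene 13 (γ-prenylation, O-methylation, diketene annulation that builds the dione ring on the cyclopentanone).
4. 12 ⇒ cyclopentanone 6 + (S)-lavandulol 10 (enolate alkylation via the triflate); 10 ⇐ 3-methylbut-2-enoic acid 7 + prenyl bromide 8.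
5. 6 ⇐ 2-methylcyclopent-2-en-1-one 1 + bromide 2 + MeI. Ring order: cyclopentane (bought) → six-membered dione ring (step 6) → bicyclo[3.3.1]nonane by ring expansion (step 9).

Assumptions: prenyl = 3-methylbut-2-en-1-yl; Lav = (2R)-5-methyl-2-(prop-1-en-2-yl)hex-4-en-1-yl (the group delivered by (S)-lavandulol; it is R only through CIP priority once attached); core numbering from 18 on is C1 (prenyl bridgehead next to CMe2), C2 (OMe), C3, C4 (C=O), C5 (Lav bridgehead), C6, C7 (CH-prenyl), C8 (CMe2), C9 (bridging C=O); lithium enolates made by simple deprotonation count as the reactive form of the numbered compound; the antipode of the ligand (step 1) and of the chiral amine (step 3) is the one that gives the stated product.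

## Route

Step 1
Reactants: 1 2-methylcyclopent-2-en-1-one; 2 4-bromo-2-methylbut-1-ene
Product: 5 (R)-2,2-dimethyl-3-(3-methylbut-3-en-1-yl)cyclopentan-1-one, via isopentenyl Grignard reagent 3 (not isolated), via bromomagnesium enolate 4 (not isolated)
Conditions: 2, Mg, Et2O; CuBr·SMe2 (5 mol%), Rev-Josiphos (6 mol%), t-BuOMe, −78 °C, slow addition of 3; then MeI, DMPU, −78 °C → rt
Reagents that add atoms: iodomethane, CI
Why: Asymmetric conjugate addition of a primary alkyl Grignard reagent to an α-methyl cyclic enone under monovalent copper/ferrocenyl diphosphine catalysis sets the ring stereocentre (future C7) by ligand control, and C-methylation of the regiodefined magnesium enolate (enolate alkylation) builds the gem-dimethyl carbon.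

Step 2
Reactants: 5 (R)-2,2-dimethyl-3-(3-methylbut-3-en-1-yl)cyclopentan-1-one
Product: 6 (S)-2,2-dimethyl-3-(3-methylbut-2-en-1-yl)cyclopentan-1-one
Conditions: Co(salen)Cl (3 mol%; salen = N,N′-bis(3,5-di-tert-butylsalicylidene)-1,2-cyclohexanediaminate), PhSiH3 (6 mol%), benzene, rt
Reagents that add atoms: none
Why: Cobalt hydride hydrogen-atom-transfer alkene transposition moves the 1,1-disubstituted alkene by one position to the thermodynamically preferred trisubstituted prenyl alkene without touching the stereocentre (R becomes S only through CIP priorities).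

Step 3
Reactants: 7 3-methylbut-2-enoic acid; 8 1-bromo-3-methylbut-2-ene (prenyl bromide)
Product: 9 (S)-5-methyl-2-(prop-1-en-2-yl)hex-4-enoic acid ((S)-lavandulic acid)
Conditions: N1,N3-bis[1-phenyl-2-(piperidin-1-yl)ethyl]propane-1,3-diamine (single enantiomer, 1.05 equiv), n-BuLi (4.0 equiv), THF, 0 °C; 8, −78 °C; aq. HCl (amine recovered)
Reagents that add atoms: none
Why: Deconjugative α-alkylation of the lithium dienediolate of a 2-alkenoic acid (α-attack is the normal course with allylic bromides) is made enantioselective by a mixed aggregate with a recoverable C2-symmetric chiral lithium amide, which sets the side-chain stereocentre.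

Step 4
Reactants: 9 (S)-lavandulic acid
Product: 10 (S)-5-methyl-2-(prop-1-en-2-yl)hex-4-en-1-ol ((S)-lavandulol)
Conditions: LiAlH4, THF, 0 °C → rt
Reagents that add atoms: none
Why: Hydride reduction of a carboxylic acid to the primary alcohol leaves the isolated alkenes and the non-acidic α-stereocentre untouched.

Step 5
Reactants: 10 (S)-lavandulol; 6 (S)-2,2-dimethyl-3-(3-methylbut-2-en-1-yl)cyclopentan-1-one
Product: 12 (3R,5RS)-2,2-dimethyl-3-prenyl-5-Lav-cyclopentan-1-one, via (S)-lavandulyl triflate 11 (not isolated)
Conditions: 10, Tf2O, 2,6-lutidine, CH2Cl2, −78 °C (11 used cold at once); 6, lithium diisopropylamide, THF, −78 °C; then 11, −78 → −20 °C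
Reagents that add atoms: none
Why: SN2 C-alkylation of the only possible (C5) lithium enolate of 6 by a primary triflate, chosen because the β-branched electrophile is too slow as a halide; the new C5 centre is re-enolised in step 6 and the side-chain centre is not involved.

Step 6
Reactants: 12 (3R,5RS)-2,2-dimethyl-3-prenyl-5-Lav-cyclopentan-1-one; 13 diketene (4-methyleneoxetan-2-one)
Product: 15 cis-fused 7a-hydroxy-1,1-dimethyl-2-prenyl-3a-Lav-hexahydro-1H-indene-4,6(5H,7H)-dione (2-prenyl/3a-Lav/7a-OH all cis; enolised dione), via acetoacetyl ketone lithium enolate 14 (not isolated)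
Conditions: lithium diisopropylamide, THF, −78 → 0 °C; 13, −78 → −30 °C; aq. NH4Cl
Reagents that add atoms: none
Why: Diketene annulation, in which the tetrasubstituted lithium enolate is C-acylated by ring-opening of diketene on the face anti to the ring prenyl group (sets the quaternary carbon, future C5) and the liberated methyl ketone enolate then adds to the adjacent ring ketone in an intramolecular aldol reaction to close the cis-fused hydrindane (sets the carbinol carbon, future C9).

Step 7
Reactants: 15 hydrindane hydroxy-dione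
Product: 16 7a-hydroxy-6-methoxy-1,1-dimethyl-2-prenyl-3a-Lav-1,2,3,3a,7,7a-hexahydro-4H-inden-4-one (configuration as in 15)
Conditions: TMSCHN2, diisopropylethylamine, MeCN/MeOH 9:1, 0 °C → rt
Reagents that add atoms: (trimethylsilyl)diazomethane, C[Si](C)(C)C=[N+]=[N-]
Why: O-Methylation of the cyclic 1,3-dione (vinylogous acid) occurs preferentially at the oxygen flanked by CH2 and not at the one next to the quaternary carbon, which places OMe on the future C2; the minor regioisomer is hydrolysed and recycled.

Step 8
Reactants: 16 hydrindane methyl vinylogous ester; 8 1-bromo-3-methylbut-2-ene (prenyl bromide)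
Product: 17 7a-hydroxy-6-methoxy-1,1-dimethyl-2,7-diprenyl-3a-Lav-1,2,3,3a,7,7a-hexahydro-4H-inden-4-one (7RS)
Conditions: lithium diisopropylamide (2.3 equiv), THF, −78 → −30 °C; 8, −78 → −20 °C; aq. NH4Cl
Reagents that add atoms: none
Why: γ-Alkylation of a vinylogous ester whose α′ carbon is quaternary, in which the alkoxide/cross-conjugated dienolate dianion reacts with prenyl bromide at the γ-carbon (extended enolate alkylation as in tetronate and 3-alkoxyenone chemistry); the new centre is planarised again in step 9.

Step 9
Reactants: 17 γ-prenylated hydrindane vinylogous ester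
Product: 18 2-methoxy-8,8-dimethyl-1,7-diprenyl-5-Lav-bicyclo[3.3.1]non-2-ene-4,9-dione (configuration as in 21)
Conditions: PhI(OAc)2 (1.5 equiv), KOH (5 equiv), MeOH, 0 °C → rt
Reagents that add atoms: none
Why: Proposed new method: trivalent-iodine-mediated oxidative semipinacol ring expansion onto a fully substituted migration terminus, in which KOH/MeOH regenerates the γ-dienolate, this attacks PhI(OMe)2 (at O, C3 or the γ-carbon), and loss of PhI is coupled to 1,2-migration of the anti-periplanar CMe2–C(O−) ring bond of the cis-fused tertiary alkoxide to the prenylated γ-carbon (direct or allylically transposed displacement, so the hindered carbon need not carry iodine), which expands the cyclopentane to the bridged cyclohexanone, creates quaternary C1 with its configuration fixed by the bridge relative to C5 and turns the alkoxide into the C9 ketone; the closest known reactions are the same oxidative 1,2-shift at an unsubstituted γ-CH2 of such hydrindanones and the Moriarty α-oxidation of ketone enolates.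

Step 10
Reactants: 18 bicyclic vinylogous ester; 19 benzaldehyde
Product: 20 3-[hydroxy(phenyl)methyl]-2-methoxy-8,8-dimethyl-1,7-diprenyl-5-Lav-bicyclo[3.3.1]non-2-ene-4,9-dione (carbinol epimers)
Conditions: lithium 2,2,6,6-tetramethylpiperidide, THF, −78 °C; 19, −78 °C; aq. NH4Cl
Reagents that add atoms: none
Why: Vinylic lithiation of the β-methoxy enone at C3 (the only acidic site once both bridgeheads are quaternary) with a hindered lithium amide, followed by 1,2-addition to benzaldehyde; the carbinol centre is removed in step 11.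

Step 11
Reactants: 20 C3 carbinol
Product: 21 (1R,5R,7R)-3-benzoyl-2-methoxy-8,8-dimethyl-1,7-diprenyl-5-Lav-bicyclo[3.3.1]non-2-ene-4,9-dione (CNP0385193.1)
Conditions: Dess–Martin periodinane, NaHCO3, CH2Cl2, rt
Reagents that add atoms: none
Why: Dess–Martin oxidation of the secondary benzylic/allylic alcohol gives the aryl ketone without affecting alkenes or any stereocentre.

## Compound list

1 | 2-methylcyclopent-2-en-1-one | CC1=CCCC1=O | starting material
2 | 4-bromo-2-methylbut-1-ene | C=C(C)CCBr | starting material
3 | (3-methylbut-3-en-1-yl)magnesium bromide | C=C(C)CC[Mg]Br | intermediate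
4 | bromomagnesium (R)-2-methyl-3-(3-methylbut-3-en-1-yl)cyclopent-1-en-1-olate | Br[Mg]OC1=C(C)[C@H](CCC(C)=C)CC1 | intermediate
5 | (R)-2,2-dimethyl-3-(3-methylbut-3-en-1-yl)cyclopentan-1-one | O=C1CC[C@@H](CCC(C)=C)C1(C)C | intermediate
6 | (S)-2,2-dimethyl-3-(3-methylbut-2-en-1-yl)cyclopentan-1-one | O=C1CC[C@@H](CC=C(C)C)C1(C)C | intermediate
7 | 3-methylbut-2-enoic acid | CC(C)=CC(=O)O | starting material
8 | 1-bromo-3-methylbut-2-ene (prenyl bromide) | CC(C)=CCBr | starting material
9 | (S)-5-methyl-2-(prop-1-en-2-yl)hex-4-enoic acid | C=C(C)[C@H](CC=C(C)C)C(=O)O | intermediate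
10 | (S)-5-methyl-2-(prop-1-en-2-yl)hex-4-en-1-ol | C=C(C)[C@H](CC=C(C)C)CO | intermediate
11 | (S)-lavandulyl trifluoromethanesulfonate | C=C(C)[C@H](CC=C(C)C)COS(=O)(=O)C(F)(F)F | intermediate
12 | (3R,5RS)-2,2-dimethyl-3-prenyl-5-Lav-cyclopentan-1-one | C=C(C)[C@H](CC=C(C)C)CC1C[C@@H](CC=C(C)C)C(C)(C)C1=O | intermediate
13 | diketene (4-methyleneoxetan-2-one) | C=C1CC(=O)O1 | starting material
14 | lithium enolate of the 2-acetoacetyl ketone (acyl group trans to ring prenyl) | C=C(C)[C@H](CC=C(C)C)C[C@@]1(C(=O)CC(=C)O[Li])C[C@@H](CC=C(C)C)C(C)(C)C1=O | intermediate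
15 | cis-fused hydrindane hydroxy-dione (2-prenyl, 3a-Lav, 7a-OH all cis) | C=C(C)[C@H](CC=C(C)C)C[C@@]12C[C@@H](CC=C(C)C)C(C)(C)[C@]1(O)CC(=O)CC2=O | intermediate
16 | 6-methoxy hydrindenone (methyl vinylogous ester of 15) | C=C(C)[C@H](CC=C(C)C)C[C@@]12C[C@@H](CC=C(C)C)C(C)(C)[C@]1(O)CC(OC)=CC2=O | intermediate
17 | 7-prenyl derivative of 16 (7RS) | C=C(C)[C@H](CC=C(C)C)C[C@@]12C[C@@H](CC=C(C)C)C(C)(C)[C@]1(O)C(CC=C(C)C)C(OC)=CC2=O | intermediate
18 | 2-methoxy-8,8-dimethyl-1,7-diprenyl-5-Lav-bicyclo[3.3.1]non-2-ene-4,9-dione | C=C(C)[C@H](CC=C(C)C)C[C@@]12C[C@@H](CC=C(C)C)C(C)(C)[C@@](CC=C(C)C)(C1=O)C(OC)=CC2=O | intermediate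
19 | benzaldehyde | O=Cc1ccccc1 | starting material
20 | 3-[hydroxy(phenyl)methyl] derivative of 18 | C=C(C)[C@H](CC=C(C)C)C[C@@]12C[C@@H](CC=C(C)C)C(C)(C)[C@@](CC=C(C)C)(C1=O)C(OC)=C(C(O)c1ccccc1)C2=O | intermediate
21 | (1R,5R,7R)-3-benzoyl-2-methoxy-8,8-dimethyl-1,7-diprenyl-5-Lav-bicyclo[3.3.1]non-2-ene-4,9-dione | C=C(C)[C@H](CC=C(C)C)C[C@@]12C[C@@H](CC=C(C)C)C(C)(C)[C@@](CC=C(C)C)(C1=O)C(OC)=C(C(=O)c1ccccc1)C2=O | target

## Step count and risks

Total step count: 11. Longest linear sequence: 9 steps (1, 2, 5–11; the branch 3, 4, 5–11 is also 9).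

Steps most likely to fail:

**Step 9 (proposed new step).** The tertiary γ-C–H is less acidic than the CH2 of the known substrate, and elimination to a dienyl ether or retro-aldol cleavage may compete with the shift. Fallback, known chemistry: set out from 16 and omit step 8. Compound 16 is ring-expanded as such with PhI(OAc)2/KOH/MeOH, the 1,2-shift onto an unsubstituted γ-CH2 being the established case, to give the C1–H bicyclo[3.3.1]nonane vinylogous ester F1. Bridgehead deprotonation of F1 with lithium diisopropylamide at −78 °C and quench with prenyl bromide 8 (bridgehead carbanion alkylation) then gives 18, where the route is rejoined.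

**Step 5.** The β-branched triflate may give E2 elimination or O-alkylation with the lithium enolate. Fallback: set out from 6 and 10. Ketone 6 is condensed with 1,1-dimethylhydrazine to the N,N-dimethylhydrazone F2. Alcohol 10 is converted with I2/PPh3/imidazole to (S)-lavandulyl iodide F3. F2 is deprotonated with lithium diisopropylamide and the azaenolate, far more nucleophilic and C-selective, is alkylated with F3 to the hydrazone F4. Hydrolysis with oxalic acid in Et2O/H2O returns the route at 12.

**Step 3.** Enantioselectivity of the chiral-amide-controlled dienediolate alkylation may be insufficient for this substrate. Fallback: set out from 7 and 8. The dienediolate of 7 (lithium diisopropylamide, 2 equiv) is alkylated with 8 without chiral amine to racemic lavandulic acid F5. LiAlH4 reduction gives racemic lavandulol F6. Lipase-catalysed kinetic resolution with vinyl acetate, run past half conversion, gives (R)-lavandulyl acetate F7 and leaves the S alcohol, which is 10. This is written for the case in which the R alcohol is acylated faster; with the opposite preference the S acetate is collected and methanolysed.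

Further compounds
F1 | step 9 | 2-methoxy-8,8-dimethyl-7-prenyl-5-Lav-bicyclo[3.3.1]non-2-ene-4,9-dione (18 lacking the C1 prenyl group) | C=C(C)[C@H](CC=C(C)C)C[C@@]12C[C@@H](CC=C(C)C)C(C)(C)[C@@H](C1=O)C(OC)=CC2=O
F2 | step 5 | N,N-dimethylhydrazone of 6 | CN(C)N=C1CC[C@@H](CC=C(C)C)C1(C)C
F3 | step 5 | (S)-lavandulyl iodide | C=C(C)[C@H](CC=C(C)C)CI
F4 | step 5 | N,N-dimethylhydrazone of 12 | C=C(C)[C@H](CC=C(C)C)CC1C[C@@H](CC=C(C)C)C(C)(C)C1=NN(C)C
F5 | step 3 | racemic lavandulic acid | C=C(C)C(CC=C(C)C)C(=O)O
F6 | step 3 | racemic lavandulol | C=C(C)C(CC=C(C)C)CO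
F7 | step 3 | (R)-lavandulyl acetate | C=C(C)[C@@H](CC=C(C)C)COC(C)=O
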